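The runs are calculated for substances that don't exist; noise was put on by code.

Amounts first: two earlier runs and a new flask hold the same equivalents of reagent and differ in the starting material charged. I want the share of target in target plus isomer of the product, early and late.

| setting | green | red | flask |
|---|---|---|---|
| starting material | 18 mM | 29 mM | 13 mM |
| reagent | 2.5 equiv | 2.5 equiv | 2.50 equiv |
| remark | run made earlier | run made earlier |  |
| time |  |  | 2.5 d |

| run | time / d | target / % | isomer of the product / % |
|---|---|---|---|
| green | 0.250 | 45.8 | 29.4 |
| green | 0.833 | 54.8 | 38.8 |
| green | 1.25 | 54.9 | 38.6 |
| green | 2.00 | 55.3 | 38.8 |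
| green | 3.00 | 55.9 | 38.8 |
| red | 0.250 | 59.4 | 26.3 |
| red | 0.833 | 64.7 | 31.4 |
| red | 1.25 | 65.3 | 31.1 |
| red | 2.00 | 65.4 | 31.2 |
| red | 3.00 | 65.4 | 32.4 |

(each reading ± 0.5 percentage points)

- share of target in target plus isomer of the product at 20 min
- share of target in target plus isomer of the product at 2.5 d



In the green run, target plus isomer of the product stand at 75.2% of the starting material charged at 0.250 d and 93.6% at 0.833 d. The curve climbs steeply, bends between those readings and runs level. If I let the bend move out in inverse proportion to the charge, this flask reaches it by 1.15 d, earlier than 2.5 d, so I read the late answer off the level.

Let R be target over isomer of the product on that level, a selectivity factor. The four level readings of each run give 1.43 for green and 2.07 for red. I carry m, the rise of R per unit of starting material charged: 0.0585 /mM. Going down this line from green to the flask's charge gives R = 1.13, so the share R/(1+R) is 53.1%. The first reading comes later than 20 min, so my line is silent there.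

The forecast gives 56% (52% to 60%) early and 52.7% (49.5% to 55.5%) late, a little below mine. Its early ground: “Selectivity therefore falls as reagent and starting material deplete”.

The flask gives 86.1% and 52.8%.

    starting material ⇌ other conformer (K = 0.620, k = 0.160 /h)
    starting material + reagent → target (k = 4.50 /M/h)
    reagent + other conformer → isomer of the product (k = 31.0 /M/h)
    2 other conformer → self-condensation product (k = 110 /M/h)

The early share stands 30 percentage points above the forecast. In this flask, target leads at 0.0750 d, 19.5% against 10.1% of isomer of the product, while starting material passes to other conformer. By 1.25 d, 0.187% of starting material and 0.0426% of other conformer stand, with target at 48.9% and isomer of the product at 43.6%. With m at 0.0585 /mM, my line stood at 53.1% for this flask's late share, and the flask gives 52.8%. For the neighbour charged with 7.8 mM, m gives R = 0.829, a share of 45.3%; the computed share is 44.5%.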